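A small charge of Q, 34 mM against 44.2 mM of G in larch and birch, can be booked form by form. Q slips reversibly to J; Q, E and D each trade one G for one Z, climbing to E, D and X; E leaks to L. So E and L hold one spent G per Q, D two, X 3.

| setting | summer | noon | larch | birch |
|---|---|---|---|---|
| Q | 34 mM | 34 mM | 34 mM | 34 mM |
| G | 62 mM | 97 mM | 44.2 mM | 44.2 mM |
| remark | run made earlier | run made earlier |  |  |
| time |  |  | 15 h | 50 h |

| run | time / h | X / % | E / % | Q / % | D / % |
|---|---|---|---|---|---|
| summer | 1.00 | 9 | 20 | 48 | 7 |
| summer | 3.00 | 15 | 8 | 36 | 17 |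
| summer | 5.00 | 17 | 9 | 29 | 21 |
| summer | 8.00 | 13 | 7 | 30 | 17 |
| summer | 12.0 | 16 | 7 | 29 | 17 |
| summer | 15.0 | 12 | 6 | 26 | 20 |
| noon | 2.50 | 25 | 11 | 25 | 23 |
| noon | 5.00 | 24 | 6 | 22 | 22 |
| noon | 8.00 | 22 | 8 | 20 | 25 |
| noon | 10.0 | 21 | 6 | 20 | 24 |
| noon | 12.0 | 26 | 7 | 21 | 21 |
| noon | 15.0 | 24 | 6 | 23 | 21 |

(scatter of a reading: 1.5 percentage points)

- the numbers in the tables scatter by 1.5 percentage points (one standard deviation)
- what may be going on: Q <-> J; Q + G <-> Z + E; E -> L; E + G <-> Z + D; D + G <-> Z + X
- a reading of Q is of its free form alone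

- which of these there is most of at the end, counted by the Q in it, larch (X / Q / E / D)
- which of these there is most of at the end, counted by the Q in it, birch (X / Q / E / D)
- how much there is at the end of the one of these that leads, in percent of the Q charged: larch
- how much there is at the end of the one of these that leads, in percent of the Q charged: birch

I started from noon, which from 8.00 h on averaged Q 21.0 %, E 6.75 %, D 22.7 % and X 23.2 %, leaving a gap of 26.3 % that I called J. That book gives cZ 41.5 mM, so cZ/cG read 0.747. This exchange ratio r, cZ/cG, is the variable in the reaction quotient of each exchange step: with the steps at rest, E/Q goes as one over r, D/Q over its square, X/Q over its cube, and at noon's value Q, D and X read about level.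

For larch, scaling noon's shares, r = 1 gave Q 28.1 %, but that book handed back 1.58. Trying 1.30 gave Q 33.3 % and handed back 0.645. A straight line crosses at 1.14, with Q 30.9 %; r stands above noon's, so Q leads.

The weak link was L, which this book ignored. After 8.00 h the gap rose by 2 percentage points on average over summer and noon, a reading inside the scatter. Read as L, it gives 4.29 % in larch and 14.3 % in birch, so I committed to Q 29.6 % and 26.5 %.

The forecast also named Q in both flasks, “which favours free Q”, but with Z/G near 1.75 to 1.9: larch 36 % (31 % to 41 %), birch 22 % (16 % to 28 %), with L at 55% in birch against my figure.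

Q led, with 31.7 % in larch and 29.5 % in birch, where L stood at 12.3 %.

    Q ⇌ J (K = 0.990, k = 0.250 h⁻¹)
    Q + G ⇌ Z + E (K = 0.270, k = 23.0 M⁻¹ h⁻¹)
    E → L (k = 0.0340 h⁻¹)
    E + G ⇌ Z + D (K = 2.70, k = 20.0 M⁻¹ h⁻¹)
    D + G ⇌ Z + X (K = 0.840, k = 140 M⁻¹ h⁻¹)

Birch ended at r = 1.27, above noon's reading. A neighbour of birch, charged with 110 mM of G, ended at 0.749, level with noon's. At that r noon's shares put X/Q at 1.10, and in that neighbour X led with 25.2 %, over D at 22.4 % and Q at 17.1 %, an X/Q of 1.47.

All runs are simulated for an exercise.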